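**Retrosynthetic overview**
1. Target 13 ⇐ trityl ether 12; acidic detritylation is the last step.
2. Ring A, the tetronic acid and the only ring, is closed once and late by Lacey–Dieckmann cyclisation (C3–C4) of the β-ketoacyl glycerate 11.
3. 11 ⇐ acyl Meldrum's acid 6 + hydroxy ester 9 (O-acylation through an acylketene).
4. Key C–C bond (the future bond between ring carbon C3 and the side-chain carbonyl): intermolecular Claisen-type C-acylation of Meldrum's acid 5 with acid 4, joining the lipid chain to the C2 unit that becomes C2/C3 of ring A.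
5. 4 ⇐ methyl 11-bromoundecanoate 1 + iBuMgBr 2; 9 ⇐ methyl (S)-isopropylidene glycerate 7, which supplies C5 in the (S) configuration.

Assumption: the target is read as the (S)-enantiomer at C5 (L-glycerate series) of 3-(13-methyltetradecanoyl)-5-(hydroxymethyl)tetronic acid, drawn as one of its enol tautomers.

**Step 1**
Reactants: 1 methyl 11-bromoundecanoate; 2 isobutylmagnesium bromide
Product: 3 methyl 13-methyltetradecanoate
Conditions: iBuMgBr (1.3 equiv, slow addition), Li2CuCl4 (3 mol %), NMP (4 equiv), THF, 0 °C → rt; NH4Cl aq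
Reagents that add atoms: none
Why: Kochi-type copper-catalysed alkyl–alkyl cross-coupling of a primary bromide with a primary Grignard reagent outruns addition to the methyl ester when the Grignard is added slowly with NMP present; no stereocentre is involved.

**Step 2**
Reactants: 3 methyl 13-methyltetradecanoate
Product: 4 13-methyltetradecanoic acid
Conditions: LiOH·H2O (3 equiv), THF/MeOH/H2O 3:1:1, rt → 40 °C; then 1 M HCl to pH 2
Reagents that add atoms: lithium hydroxide, [Li+].[OH-]
Why: Saponification of an unhindered methyl ester is essentially quantitative and the acid is purified by simple acid–base extraction.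

**Step 3**
Reactants: 4 13-methyltetradecanoic acid; 5 Meldrum's acid (2,2-dimethyl-1,3-dioxane-4,6-dione)
Product: 6 5-(1-hydroxy-13-methyltetradecylidene)-2,2-dimethyl-1,3-dioxane-4,6-dione
Conditions: DCC (1.1 equiv), DMAP (1.5 equiv), CH2Cl2, 0 °C → rt, 16 h; filter, 1 M KHSO4 wash
Reagents that add atoms: none
Why: Intermolecular Claisen-type C-acylation (Oikawa–Yonemitsu acyl Meldrum's acid synthesis): the DCC/DMAP-activated acid is attacked at carbon by the very acidic Meldrum's acid, and the fully enolised tricarbonyl product cannot react further.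

**Step 4**
Reactants: 7 methyl (S)-2,2-dimethyl-1,3-dioxolane-4-carboxylate
Product: 8 methyl (S)-2,3-dihydroxypropanoate (methyl L-glycerate)
Conditions: Amberlyst-15 (H+ form), dry MeOH, rt, 16 h; filter, concentrate
Reagents that add atoms: none
Why: Acid-catalysed transketalisation to methanol removes the acetonide without an aqueous work-up, leaves the methyl ester unchanged and does not touch the chiral-pool (S) centre that becomes C5.

**Step 5**
Reactants: 8 methyl (S)-2,3-dihydroxypropanoate
Product: 9 methyl (S)-2-hydroxy-3-(trityloxy)propanoate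
Conditions: TrCl (1.05 equiv), Et3N (1.5 equiv), DMAP (5 mol %), CH2Cl2, 0 °C → rt
Reagents that add atoms: trityl chloride, ClC(c1ccccc1)(c1ccccc1)c1ccccc1
Why: Selective tritylation (SN1-type etherification): the bulky trityl cation reacts only at the primary hydroxyl, leaving the secondary α-hydroxyl free for acylation.

**Step 6**
Reactants: 6 5-(1-hydroxy-13-methyltetradecylidene)-2,2-dimethyl-1,3-dioxane-4,6-dione (1.1 equiv); 9 methyl (S)-2-hydroxy-3-(trityloxy)propanoate
Product: 11 methyl (S)-2-[(15-methyl-3-oxohexadecanoyl)oxy]-3-(trityloxy)propanoate, via acylketene 10 (not isolated)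
Conditions: toluene, 100 °C, 3 h
Reagents that add atoms: none
Why: Thermal retro-hetero-Diels–Alder fragmentation of the acyl Meldrum's acid releases an acylketene that the secondary alcohol traps to give the β-keto ester without added base or acid, so the stereocentre is untouched.

**Step 7**
Reactants: 11 methyl (S)-2-[(15-methyl-3-oxohexadecanoyl)oxy]-3-(trityloxy)propanoate
Product: 12 (S)-4-hydroxy-3-(13-methyltetradecanoyl)-5-[(trityloxy)methyl]furan-2(5H)-one
Conditions: Bu4NF (TBAF, 1.0 M in THF, 2.5 equiv), THF, rt, 4–16 h; then cold 1 M HCl, EtOAc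
Reagents that add atoms: none
Why: Fluoride-mediated Lacey–Dieckmann cyclisation (intramolecular Claisen): the mild base deprotonates only the β-keto ester CH2, which attacks the methyl ester to close ring A, and the product is held as its unreactive enolate so the (S) centre at C5 is retained.

**Step 8**
Reactants: 12 (S)-4-hydroxy-3-(13-methyltetradecanoyl)-5-[(trityloxy)methyl]furan-2(5H)-one
Product: 13 (S)-4-hydroxy-5-(hydroxymethyl)-3-(13-methyltetradecanoyl)furan-2(5H)-one
Conditions: HCl (1.25 M in MeOH, 2 equiv), CH2Cl2/MeOH 1:1, 0 °C → rt, 2 h; purify on RP-C18 (MeOH/H2O, 0.1 % HCO2H), not on normal silica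
Reagents that add atoms: none
Why: Acid-catalysed SN1 cleavage of the trityl ether, with methanol trapping the trityl cation irreversibly; the acidic acyltetronic acid core tolerates dilute acid and no bond at C5 is broken.

**Compound list**
1 | methyl 11-bromoundecanoate | BrCCCCCCCCCCC(=O)OC | starting material
2 | isobutylmagnesium bromide (iBuMgBr) | CC(C)C[Mg]Br | starting material
3 | methyl 13-methyltetradecanoate | CC(C)CCCCCCCCCCCC(=O)OC | intermediate
4 | 13-methyltetradecanoic acid | CC(C)CCCCCCCCCCCC(=O)O | intermediate
5 | Meldrum's acid (2,2-dimethyl-1,3-dioxane-4,6-dione) | CC1(C)OC(=O)CC(=O)O1 | starting material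
6 | 5-(1-hydroxy-13-methyltetradecylidene)-2,2-dimethyl-1,3-dioxane-4,6-dione | CC(C)CCCCCCCCCCCC(O)=C1C(=O)OC(C)(C)OC1=O | intermediate
7 | methyl (S)-2,2-dimethyl-1,3-dioxolane-4-carboxylate | COC(=O)[C@@H]1COC(C)(C)O1 | starting material
8 | methyl (S)-2,3-dihydroxypropanoate | COC(=O)[C@@H](O)CO | intermediate
9 | methyl (S)-2-hydroxy-3-(trityloxy)propanoate | COC(=O)[C@@H](O)COC(c1ccccc1)(c1ccccc1)c1ccccc1 | intermediate
10 | acylketene, 15-methylhexadec-1-ene-1,3-dione (not isolated) | CC(C)CCCCCCCCCCCC(=O)C=C=O | intermediate
11 | methyl (S)-2-[(15-methyl-3-oxohexadecanoyl)oxy]-3-(trityloxy)propanoate | CC(C)CCCCCCCCCCCC(=O)CC(=O)O[C@@H](COC(c1ccccc1)(c1ccccc1)c1ccccc1)C(=O)OC | intermediate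
12 | (S)-4-hydroxy-3-(13-methyltetradecanoyl)-5-[(trityloxy)methyl]furan-2(5H)-one | CC(C)CCCCCCCCCCCC(=O)C1=C(O)[C@H](COC(c2ccccc2)(c2ccccc2)c2ccccc2)OC1=O | intermediate
13 | (S)-4-hydroxy-5-(hydroxymethyl)-3-(13-methyltetradecanoyl)furan-2(5H)-one | CC(C)CCCCCCCCCCCC(=O)C1=C(O)[C@H](CO)OC1=O | target

**Totals**
Total step count: 8.
Longest linear sequence: 6 steps (steps 1, 2, 3, 6, 7, 8; the glycerate branch, steps 4 and 5, joins at step 6).

**Three steps most likely to fail**

Step 7 (Dieckmann closure): the risks are slow closure, partial loss of configuration at C5, or β-elimination of trityloxide to the 5-methylene compound. The fallback sets out from 9 (and uses acid 4) and comes back at 12; it builds ring A first and attaches the acyl group afterwards. Alcohol 9 is acetylated (Ac2O, pyridine, DMAP) to methyl (S)-2-acetoxy-3-(trityloxy)propanoate F1. F1 is cyclised at −78 °C with LiN(SiMe3)2 (2.2 equiv, THF) to (S)-4-hydroxy-5-[(trityloxy)methyl]furan-2(5H)-one F2. F2 and 4 are then joined with DCC/DMAP in CH2Cl2, first giving the enol ester (S)-5-oxo-2-[(trityloxy)methyl]-2,5-dihydrofuran-3-yl 13-methyltetradecanoate F3. In the same flask, DMAP/Et3N moves the acyl group from oxygen to C3 to give 12.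

Step 6 (acylketene transfer): the risks are trityl loss caused by the acidic acyl Meldrum's acid at 100 °C, or poor trapping by the hindered secondary alcohol. The fallback sets out from 6 (and uses 9) and comes back at 11; it replaces the thermal ketene transfer by a room-temperature thioester activation. Compound 6 is heated with 2-methylpropane-2-thiol in toluene to give S-tert-butyl 15-methyl-3-oxohexadecanethioate F4. F4 is coupled with 9 by AgOCOCF3 in THF at rt to give 11.

Step 1 (copper-catalysed coupling): the risks are Grignard attack on the ester, or homocoupling and reduction of the bromide. The fallback sets out from 1 and comes back at 3; it replaces the cross-coupling by olefination and hydrogenation. Compound 1 is heated with PPh3 in MeCN to give (11-methoxy-11-oxoundecyl)triphenylphosphonium bromide F5. The ylide (NaN(SiMe3)2, THF, −78 °C) is treated with isobutyraldehyde to give methyl (Z)-13-methyltetradec-11-enoate F6. Hydrogenation (H2, Pd/C, EtOAc) gives 3.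

**Further compounds**
F1 | step 7 | methyl (S)-2-acetoxy-3-(trityloxy)propanoate | COC(=O)[C@@H](OC(C)=O)COC(c1ccccc1)(c1ccccc1)c1ccccc1
F2 | step 7 | (S)-4-hydroxy-5-[(trityloxy)methyl]furan-2(5H)-one | O=C1C=C(O)[C@H](COC(c2ccccc2)(c2ccccc2)c2ccccc2)O1
F3 | step 7 | (S)-5-oxo-2-[(trityloxy)methyl]-2,5-dihydrofuran-3-yl 13-methyltetradecanoate | CC(C)CCCCCCCCCCCC(=O)OC1=CC(=O)O[C@H]1COC(c2ccccc2)(c2ccccc2)c2ccccc2
F4 | step 6 | S-tert-butyl 15-methyl-3-oxohexadecanethioate | CC(C)CCCCCCCCCCCC(=O)CC(=O)SC(C)(C)C
F5 | step 1 | (11-methoxy-11-oxoundecyl)triphenylphosphonium bromide | COC(=O)CCCCCCCCCC[P+](c1ccccc1)(c1ccccc1)c1ccccc1.[Br-]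
F6 | step 1 | methyl (Z)-13-methyltetradec-11-enoate | COC(=O)CCCCCCCCC/C=C\C(C)C
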